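The charge holds 0.550 of Z for each L or D together, so Z is the limiting reagent, and two chemists dispute what becomes of X, the product that L gives with Z.

in all of them: Q 2.4 mM
- dusk: L 0.063 M; Z 0.0693 M; D 0.063 M; run made earlier
- dawn: L 0.063 M; Z 0.0693 M; D 0.032 M; run made earlier
- winter: L 0.063 M; Z 0.0693 M; D 0.13 M; run made earlier
- autumn: L 0.13 M; Z 0.0693 M; D 0.063 M; run made earlier
- theta: L 0.063 M; Z 0.0693 M; D 0.0630 M (fed, over 5.00 d); a stirred flask in which D is dosed at a steady rate over 5.00 d without added volume, worked up at 10 d; time 10 d
- eta: L 0.063 M; Z 0.0693 M; D 0.0630 M; one stirred flow tank at steady state, fed with the mixture as stated, mean residence time 10 d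
- alpha: L 0.063 M; Z 0.0693 M; D 0.0630 M; a closed flask charged with all of it at once and left for 10 d; time 10 d
- delta: L 0.063 M; Z 0.0693 M (fed, over 5.00 d); D 0.0630 M; a stirred flask in which Z is dosed at a steady rate over 5.00 d without added volume, worked up at 10 d; time 10 d

| run | time / d | X / % | L / % |
|---|---|---|---|
| dusk | 0.417 | 18.7 | 73.1 |
| dusk | 1.25 | 12.6 | 64.0 |
| dusk | 2.00 | 9.3 | 58.6 |
| dusk | 3.00 | 5.9 | 55.8 |
| dusk | 5.00 | 2.2 | 52.7 |
| dusk | 6.00 | 1.8 | 51.3 |
| dawn | 1.67 | 34.0 | 27.7 |
| dawn | 3.00 | 28.9 | 16.4 |
| dawn | 5.00 | 25.3 | 9.5 |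
| dawn | 6.00 | 24.4 | 7.3 |
| dawn | 8.00 | 22.0 | 5.1 |
| dawn | 10.0 | 20.8 | 3.5 |
| winter | 0.833 | 4.1 | 85.8 |
| winter | 1.25 | 4.1 | 85.1 |
| winter | 2.00 | 2.8 | 82.1 |
| winter | 4.00 | 1.1 | 81.2 |
| winter | 6.00 | 0 | 81.2 |
| winter | 10.0 | 0.7 | 80.7 |
| autumn | 2.08 | 1.9 | 65.2 |
| autumn | 4.00 | 0.1 | 64.2 |
| autumn | 6.00 | 0 | 64.8 |
| autumn | 8.00 | 0.4 | 64.2 |
| autumn | 10.0 | 0.3 | 64.3 |

(scatter of a reading: 0.5 percentage points)

- the stated concentrations are those of everything mixed, before any reaction; amounts are the same in each set-up
- the feed brings no volume worth counting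
- the earlier runs were made in a closed, stirred flask

* the set-up with the highest amount of X at the outlet or at the end, in percent of the L put in ("none" if the first two lie within 2 percentage points) (theta / eta / alpha / delta / none)
* amount of X at the outlet or at the end, in percent of the L put in, theta
* amount of X at the outlet or at the end, in percent of the L put in, eta
* amount of X at the outlet or at the end, in percent of the L put in, alpha
* amount of X at the outlet or at the end, in percent of the L put in, delta

The first chemist holds that D destroys X, since X fades in each run charged with D; a flask receiving D then ends poor in X. The second holds that L destroys it: in dusk, from 2.00 d to 6.00 d, X falls 7.5 percentage points while L falls 7.3 points, about one L per X.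

I side with the second and keep her ledger. Let f be the share of L that took Z and became X. Once L has stopped taking Z, each X lost takes one more L, so X minus L, both as shares of the L charged, stays at 2f − 1. Dusk's last reading gives f = 25.2 %. In this ledger, with f below 0.5 X falls toward zero; with f above it L falls toward zero and X toward 2f − 1.

Alpha has dusk's charge and so dusk's f. Theta needs a reckoning. In dusk, with L and D charged equally, D took about 0.0534 M of Z and L took about 0.0159 M, so I count D in theta as taken about as fast as it arrives, at a dosing rate r = 0.0126 M d⁻¹. Let κ be the rate constant of L with Z, taken as second order; with L near Z, Z then loses κZ² to L and r to D. From the first dusk reading, with Z's mean taken as 0.5 of its charge, κ is roughly 17.9 L mol⁻¹ d⁻¹. The two losses match at a concentration of Z, called Z*, of √(r/κ) = 0.0265 M, and I give D about that much Z. So in theta I put f near 67.9 %, and X at the end near 35.8 %.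

The forecast, on the first view, gives 1.5 % for theta (“X builds early”, then D removes it), 5 % for eta, 0.4 % for alpha and 0.2 % for delta, and names eta.

Theta gives 48.8 %, ahead of eta's 5.72 %, alpha's 0.290 % and delta's 1.06 %, and after 100 d it stands at 48.5 %.

    L + Z + Q → Q + X (k = 1210 L² mol⁻² h⁻¹)
    D + Z + Q → Q + E (k = 7880 L² mol⁻² h⁻¹)
    2 Q ⇌ G, settled at all times (K = 230 L mol⁻¹)
    L + X → J (k = 0.542 L mol⁻¹ h⁻¹)

Read backwards, that X means f = 74.4 % in theta, above my 67.9 %. The first view keeps the region of f below 0.5, where X does fade: alpha, with dusk's reading f = 25.2 %, holds 0.290 % at 10 d and 0 % at 100 d. In alpha J, of which each one counts as two in the percentage, stands at 49.3 % of the L charged, against 2f = 50.4 %.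

The runs were generated by integration from invented constants; the scatter is artificial.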